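## Retrosynthetic overview
1. The C8 ester is cut last, giving an 8-hydroxy germacranolide and silyl-protected 2-(hydroxymethyl)acrylic acid.
2. Key cut: the C7–C8 and O6–C12 bonds together. This gives an open-chain C8 aldehyde that carries a 6,7-vinyl-oxirane acrylate. One CrCl2/LiI operation closes the ten-membered carbocycle and the γ-lactone and sets C7 and C8.
3. The 6,7-oxirane with C7 and C11–C13 comes from a C6 epoxy aldehyde and the sulfonium ylide of methyl 2-(bromomethyl)acrylate (sets C6). The C8 aldehyde comes from a prenyl alkene by ozonolysis.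
4. C9–C10 comes from a (Z)-α-iodoenoate and prenal by asymmetric Nozaki–Hiyama–Kishi coupling (sets C9). C1=C10 comes from an iodo-Wittig reaction on the C1 aldehyde.
5. C1–C6 and C15 come from nerol, and Sharpless epoxidation sets C4 and C5. Ring order: the 4,5-oxirane first, then the carbocycle and the lactone together.

Assumption: the SMILES is read literally as (4R,5S,6S,7R,8S,9R), with C3 and C6 cis on the oxirane (so nerol, not geraniol) and C2 and C9 cis on C1=C10; germacrane numbering C1–C15 is used throughout.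

## Route

Step 1
Reactants: 1 nerol
Product: 2 (2S,3R)-2,3-epoxynerol
Conditions: Ti(OiPr)4 (5 mol %), L-(+)-diethyl tartrate (7 mol %), t-BuOOH (1.5 equiv), 4 Å MS, CH2Cl2, −20 °C
Reagents that add atoms: tert-butyl hydroperoxide, CC(C)(C)OO
Why: In this Katsuki–Sharpless asymmetric epoxidation the titanium–L-(+)-tartrate complex binds the allylic alcohol and delivers oxygen to one face of the Z-alkene, which sets C4 (R) and C5 (S) with C3 and C6 cis on the oxirane (about 92% ee expected) and leaves the remote alkene untouched.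

Step 2
Reactants: 2 (2S,3R)-2,3-epoxynerol
Product: 3 3-[(2R,3S)-3-(hydroxymethyl)-2-methyloxiran-2-yl]propanal
Conditions: O3, CH2Cl2, −78 °C; then Me2S, −78 → 23 °C
Reagents that add atoms: ozone, [O-][O+]=O
Why: Criegee ozonolysis cleaves the only alkene and unmasks C1 as the aldehyde, while the oxirane, the alcohol and both stereocentres are inert at −78 °C.

Step 3
Reactants: 3 3-[(2R,3S)-3-(hydroxymethyl)-2-methyloxiran-2-yl]propanal; 4 methyl (triphenylphosphoranylidene)acetate
Product: 6 methyl (2Z)-5-[(2R,3S)-3-(hydroxymethyl)-2-methyloxiran-2-yl]-2-iodopent-2-enoate, via iodo ylide 5 (not isolated)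
Conditions: 4, NIS (1.05 equiv), CH2Cl2, −20 °C, 30 min; then 3, −20 → 23 °C
Reagents that add atoms: N-iodosuccinimide, O=C1CCC(=O)N1I
Why: Wittig olefination with the α-iodinated stabilised ylide made in the flask adds C10 and C14 and gives mainly the (Z)-α-iodoenoate (C2 cis to iodine, trans to the ester), which is the C1=C10 geometry of the target.

Step 4
Reactants: 6 methyl (2Z)-5-[(2R,3S)-3-(hydroxymethyl)-2-methyloxiran-2-yl]-2-iodopent-2-enoate; 7 3-methylbut-2-enal (prenal)
Product: 8 methyl (2E)-2-[(1S)-1-hydroxy-3-methylbut-2-en-1-yl]-5-[(2R,3S)-3-(hydroxymethyl)-2-methyloxiran-2-yl]pent-2-enoate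
Conditions: CrCl2 (4 equiv), NiCl2 (2 mol %), N-{2-[(4R)-4-tert-butyl-4,5-dihydro-1,3-oxazol-2-yl]-6-methylphenyl}methanesulfonamide (4.4 equiv), Et3N (4.4 equiv), THF, 23 °C; aq. potassium serinate work-up
Reagents that add atoms: none
Why: In this asymmetric Nozaki–Hiyama–Kishi coupling, nickel inserts into the carbon–iodine bond and passes the alkenyl group to chromium with retention of geometry, and the chiral sulfonamide on chromium steers 1,2-addition to the Re face of 7, which sets C9 (S here, R once C8 is oxidised) while the free alcohol, oxirane and ester are tolerated.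

Step 5
Reactants: 8 methyl (2E)-2-[(1S)-1-hydroxy-3-methylbut-2-en-1-yl]-5-[(2R,3S)-3-(hydroxymethyl)-2-methyloxiran-2-yl]pent-2-enoate
Product: 9 methyl (2E)-5-[(2R,3R)-3-formyl-2-methyloxiran-2-yl]-2-[(1S)-1-hydroxy-3-methylbut-2-en-1-yl]pent-2-enoate
Conditions: TEMPO (2,2,6,6-tetramethylpiperidine-1-oxyl, 10 mol %), PhI(OAc)2 (1.1 equiv), CH2Cl2, 0 → 23 °C
Reagents that add atoms: none
Why: The TEMPO/PhI(OAc)2 oxidation (Piancatelli–Margarita) takes the unhindered primary C6 alcohol to the aldehyde much faster than the hindered secondary C9 carbinol, and C5 of the epoxy aldehyde does not enolise.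

Step 6
Reactants: 9 methyl (2E)-5-[(2R,3R)-3-formyl-2-methyloxiran-2-yl]-2-[(1S)-1-hydroxy-3-methylbut-2-en-1-yl]pent-2-enoate
Product: 10 methyl (2E)-2-[(1S)-1-acetoxy-3-methylbut-2-en-1-yl]-5-[(2R,3R)-3-formyl-2-methyloxiran-2-yl]pent-2-enoate
Conditions: Ac2O (1.5 equiv), pyridine, DMAP (4-dimethylaminopyridine, 5 mol %), CH2Cl2, 0 °C
Reagents that add atoms: acetic anhydride, CC(=O)OC(C)=O
Why: Plain O-acetylation of the only remaining hydroxyl installs the C9 acetate of the target with retention.

Step 7
Reactants: 10 methyl (2E)-2-[(1S)-1-acetoxy-3-methylbut-2-en-1-yl]-5-[(2R,3R)-3-formyl-2-methyloxiran-2-yl]pent-2-enoate; 11 methyl 2-(bromomethyl)acrylate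
Product: 14 methyl (2E)-2-[(1S)-1-acetoxy-3-methylbut-2-en-1-yl]-5-{(2R,3S)-3-[(2S,3R)-3-(3-methoxy-3-oxoprop-1-en-2-yl)oxiran-2-yl]-2-methyloxiran-2-yl}pent-2-enoate, via sulfonium bromide 12 (not isolated), via allylic ylide 13 (not isolated)
Conditions: 11, tetrahydrothiophene (1.2 equiv), MeCN, 23 °C, 12 h; then 10, K2CO3 (1.5 equiv), 0 → 23 °C
Reagents that add atoms: none
Why: Johnson–Corey–Chaykovsky epoxidation with the semi-stabilised allylic sulfonium ylide adds C7 and C11–C13 at once, and the ylide carbon attacks the aldehyde in the polar Felkin–Anh sense (anti to the oxirane C–O bond, reinforced by the cis C3 chain) to set C6 (S), while the C7 centre (mainly trans oxirane) is erased in step 9.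

Step 8
Reactants: 14 bis-oxirane prenyl acetate
Product: 15 methyl (2E)-2-[(1R)-1-acetoxy-2-oxoethyl]-5-{(2R,3S)-3-[(2S,3R)-3-(3-methoxy-3-oxoprop-1-en-2-yl)oxiran-2-yl]-2-methyloxiran-2-yl}pent-2-enoate
Conditions: O3 (end point by Sudan Red 7B), CH2Cl2, −78 °C; then Me2S, −78 → 0 °C; used at once
Reagents that add atoms: ozone, [O-][O+]=O
Why: Electrophilic ozone cleaves the electron-rich trisubstituted prenyl alkene far faster than the two ester-conjugated alkenes (chemoselective Criegee ozonolysis), which frees the C8 aldehyde without touching C9.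

Step 9
Reactants: 15 bis-oxirane C8 aldehyde
Product: 18 (4R,5S,6S,7R,8S,9R)-9-acetoxy-4,5-epoxy-8-hydroxy-14-methoxy-14-oxogermacra-1(10),11(13)-dien-12,6-olide, via allylic iodide 16 (not isolated), via macrocyclic diol ester 17 (not isolated)
Conditions: CrCl2 (8 equiv), LiI (4 equiv), THF, 23 °C, 15 added by syringe pump over 12 h (final 2 mM); aq. sodium potassium tartrate work-up
Reagents that add atoms: none
Why: Proposed new method: iodide opens the acrylate-activated vinyl oxirane in SN2′ fashion at C13 (the isolated 4,5-oxirane lacks this activation), two CrCl2 reduce the allylic iodide 16 to an allylchromium held by the C6 alkoxide as a six-membered chelate with C6 cis to C13, this adds through C7 to the tethered C8 aldehyde in a closed transition state (C7–C8 syn as known for 2-alkoxycarbonylallyl chromium reagents, C8–C9 anti by the polar Felkin–Anh/Cornforth preference of the α-acetoxy aldehyde, C7 formed anti to C5 on the chelate), and only once C7 is sp3 can the C6 alkoxide reach C12 and expel methoxide to give the trans-fused lactone, so carbocycle and lactone arise in the same operation; the closest known reaction types are the Nozaki–Hiyama-type CrCl2–LiI coupling of 1,3-diene monoepoxides with aldehydes to 2-vinyl-1,3-diols, the CrCl2 allylation–lactonisation with 2-(bromomethyl)acrylates, and Nozaki–Hiyama–Kishi closures of ten-membered germacranolide rings.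

Step 10
Reactants: 19 ethyl 2-(hydroxymethyl)acrylate
Product: 20 ethyl 2-{[(tert-butyldimethylsilyl)oxy]methyl}acrylate
Conditions: TBSCl (1.1 equiv), imidazole (1.5 equiv), CH2Cl2, 0 → 23 °C
Reagents that add atoms: tert-butyldimethylsilyl chloride, CC(C)(C)[Si](C)(C)Cl
Why: Standard imidazole-promoted silylation masks the primary alcohol so that the acid cannot oligomerise during the later esterification.

Step 11
Reactants: 20 ethyl 2-{[(tert-butyldimethylsilyl)oxy]methyl}acrylate
Product: 21 2-{[(tert-butyldimethylsilyl)oxy]methyl}acrylic acid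
Conditions: LiOH (1.5 equiv), THF/H2O, 0 → 23 °C; then aq. HCl to pH 4
Reagents that add atoms: lithium hydroxide, [Li+].[OH-]
Why: Saponification of the unhindered ethyl ester is faster than conjugate addition of hydroxide, and the primary TBS ether survives the brief mild acidification.

Step 12
Reactants: 18 8-hydroxy germacranolide; 21 2-{[(tert-butyldimethylsilyl)oxy]methyl}acrylic acid
Product: 22 8-O-(2-{[(tert-butyldimethylsilyl)oxy]methyl}acryloyl) derivative of 18
Conditions: 21 (3 equiv), N,N'-diisopropylcarbodiimide (3 equiv), DMAP (4-dimethylaminopyridine, 0.3 equiv), CH2Cl2, 0 → 23 °C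
Reagents that add atoms: none
Why: Steglich esterification acylates the only free hydroxyl (C8) with retention under near-neutral conditions, and the excess of activated acid outruns 9→8 acetyl migration.

Step 13
Reactants: 22 silyl-protected target
Product: 23 target CNP0147016.1
Conditions: HF·pyridine, pyridine, THF, 0 °C
Reagents that add atoms: none
Why: Buffered fluoride desilylation removes the primary TBS ether without opening the trisubstituted oxirane, cleaving the esters or adding to the three acrylate units.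

## Compound list
1 | nerol, (2Z)-3,7-dimethylocta-2,6-dien-1-ol | CC(C)=CCC/C(C)=C\CO | starting material
2 | (2S,3R)-2,3-epoxynerol | OC[C@@H]1O[C@]1(C)CCC=C(C)C | intermediate
3 | 3-[(2R,3S)-3-(hydroxymethyl)-2-methyloxiran-2-yl]propanal | OC[C@@H]1O[C@]1(C)CCC=O | intermediate
4 | methyl (triphenylphosphoranylidene)acetate | COC(=O)C=P(c1ccccc1)(c1ccccc1)c1ccccc1 | starting material
5 | methyl iodo(triphenylphosphoranylidene)acetate (iodo ylide) | COC(=O)C(I)=P(c1ccccc1)(c1ccccc1)c1ccccc1 | intermediate
6 | methyl (2Z)-5-[(2R,3S)-3-(hydroxymethyl)-2-methyloxiran-2-yl]-2-iodopent-2-enoate | OC[C@@H]1O[C@]1(C)CC/C=C(I)/C(=O)OC | intermediate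
7 | 3-methylbut-2-enal (prenal) | CC(C)=CC=O | starting material
8 | methyl (2E)-2-[(1S)-1-hydroxy-3-methylbut-2-en-1-yl]-5-[(2R,3S)-3-(hydroxymethyl)-2-methyloxiran-2-yl]pent-2-enoate | OC[C@@H]1O[C@]1(C)CC/C=C(/C(=O)OC)[C@H](C=C(C)C)O | intermediate
9 | methyl (2E)-5-[(2R,3R)-3-formyl-2-methyloxiran-2-yl]-2-[(1S)-1-hydroxy-3-methylbut-2-en-1-yl]pent-2-enoate | O=C[C@@H]1O[C@]1(C)CC/C=C(/C(=O)OC)[C@H](C=C(C)C)O | intermediate
10 | methyl (2E)-2-[(1S)-1-acetoxy-3-methylbut-2-en-1-yl]-5-[(2R,3R)-3-formyl-2-methyloxiran-2-yl]pent-2-enoate | O=C[C@@H]1O[C@]1(C)CC/C=C(/C(=O)OC)[C@H](C=C(C)C)OC(C)=O | intermediate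
11 | methyl 2-(bromomethyl)acrylate | C=C(CBr)C(=O)OC | starting material
12 | 1-[2-(methoxycarbonyl)prop-2-en-1-yl]tetrahydrothiophenium bromide | C=C(C[S+]1CCCC1)C(=O)OC.[Br-] | intermediate
13 | allylic sulfonium ylide from 12 | C=C([CH-][S+]1CCCC1)C(=O)OC | intermediate
14 | bis-oxirane prenyl acetate (4R,5S,6S,7R,9S; 6,7-oxirane trans, bearing the acrylate at C7) | C=C(C(=O)OC)[C@H]1O[C@@H]1[C@@H]2O[C@]2(C)CC/C=C(/C(=O)OC)[C@H](C=C(C)C)OC(C)=O | intermediate
15 | bis-oxirane C8 aldehyde (4R,5S,6S,7R,9R) | C=C(C(=O)OC)[C@H]1O[C@@H]1[C@@H]2O[C@]2(C)CC/C=C(/C(=O)OC)[C@H](C=O)OC(C)=O | intermediate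
16 | C13 allylic iodide, C7=C11 with C6 cis to CH2I, C6 oxygen drawn as the alcohol | IC/C(C(=O)OC)=C\[C@H](O)[C@@H]1O[C@]1(C)CC/C=C(/C(=O)OC)[C@H](C=O)OC(C)=O | intermediate
17 | macrocyclic 6,8-diol with the C7 (methoxycarbonyl)vinyl group, before lactonisation | O[C@H]1[C@@H](C(=C)C(=O)OC)[C@H](O)[C@@H]2O[C@]2(C)CC/C=C(/C(=O)OC)[C@H]1OC(C)=O | intermediate
18 | (4R,5S,6S,7R,8S,9R)-9-acetoxy-4,5-epoxy-8-hydroxy-14-methoxy-14-oxogermacra-1(10),11(13)-dien-12,6-olide | O[C@H]1[C@H]2C(=C)C(=O)O[C@@H]2[C@@H]2O[C@]2(C)CC/C=C(/C(=O)OC)[C@H]1OC(C)=O | intermediate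
19 | ethyl 2-(hydroxymethyl)acrylate | C=C(CO)C(=O)OCC | starting material
20 | ethyl 2-{[(tert-butyldimethylsilyl)oxy]methyl}acrylate | C=C(CO[Si](C)(C)C(C)(C)C)C(=O)OCC | intermediate
21 | 2-{[(tert-butyldimethylsilyl)oxy]methyl}acrylic acid | C=C(CO[Si](C)(C)C(C)(C)C)C(=O)O | intermediate
22 | TBS ether of the target | C=C(CO[Si](C)(C)C(C)(C)C)C(=O)O[C@H]1[C@H]2C(=C)C(=O)O[C@@H]2[C@@H]2O[C@]2(C)CC/C=C(/C(=O)OC)[C@H]1OC(C)=O | intermediate
23 | CNP0147016.1 | C=C(CO)C(=O)O[C@H]1[C@H]2C(=C)C(=O)O[C@@H]2[C@@H]2O[C@]2(C)CC/C=C(/C(=O)OC)[C@H]1OC(C)=O | target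

## Step count and risks
Total steps: 13. Longest linear sequence: 11 (steps 1–9, 12, 13).

**Step 9 is the most likely to fail.**
- Ways it can fail: oligomerisation instead of ten-ring closure, attack of LiI or trivalent chromium on the 4,5-oxirane, Payne migration of the C6 alkoxide, lactonisation through O8 instead of O6, and the wrong C8 epimer if the allylchromium isomerises before it adds.
- The fallback sets out from 14 and comes back at 18. It replaces the one-pot chromium cascade by an isolated allylic bromide and an aqueous indium Barbier closure.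
- MgBr2·OEt2 in Et2O at −20 °C opens only the vinyl oxirane in SN2′ fashion and gives the C13 bromide with free C6 alcohol F1.
- Selective ozonolysis of the prenyl alkene gives the bromo aldehyde F2.
- Indium powder in THF/water at high dilution, which tolerates the free hydroxyl and is known to be syn-selective for (Z)-2-(bromomethyl)alk-2-enoates, closes C7–C8 to 17. This lactonises through O6 on silica gel to 18.

**Step 4 is second.**
- Ways it can fail: face control by the chromium ligand on a small enal is uncertain, the ligand antipode may have to be swapped, and an O-bound chromium allenolate could erode the C1=C10 geometry.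
- The fallback sets out from 6 and comes back at 8. It moves the stereocontrol from the C–C bond formation to a ketone reduction.
- Ligand-free coupling with CrCl2/NiCl2 and 7 gives the C9-epimeric diol F3.
- MnO2 oxidises only the doubly allylic carbinol and gives the hydroxy dienone F4.
- (R)-2-methyl-CBS-oxazaborolidine with BH3·SMe2 in toluene at −40 °C treats the α-branched alkenyl group as the large substituent and returns the (S)-carbinol 8.

**Step 7 is third.**
- Ways it can fail: the 2-(alkoxycarbonyl)allyl sulfonium salt is itself a Michael acceptor and may self-condense, the ylide may react through C13, and the facial selectivity at C6 rests on substrate control alone.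

## Further compounds
F1 | step 9 | C13 allylic bromide with free C6 alcohol and intact prenyl acetate | BrC/C(C(=O)OC)=C\[C@H](O)[C@@H]1O[C@]1(C)CC/C=C(/C(=O)OC)[C@H](C=C(C)C)OC(C)=O
F2 | step 9 | C13 allylic bromide with free C6 alcohol and C8 aldehyde | BrC/C(C(=O)OC)=C\[C@H](O)[C@@H]1O[C@]1(C)CC/C=C(/C(=O)OC)[C@H](C=O)OC(C)=O
F3 | step 4 | C9-epimeric mixture of diol 8 | OC[C@@H]1O[C@]1(C)CC/C=C(/C(=O)OC)C(O)C=C(C)C
F4 | step 4 | C9 ketone (hydroxy dienone) | OC[C@@H]1O[C@]1(C)CC/C=C(/C(=O)OC)C(=O)C=C(C)C
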